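The readings were computed with constants of no real substance; scatter was added.

Slowness in these runs need not come from a flask merely using up what it holds.

the same everywhere: starting material 0.050 M; reagent 0.0525 M; free catalyst 1.2 mM; added ligand 3.3 mM
- dawn: second substrate 0.025 M; the very flask that is asked about, followed so far
- midnight: second substrate 0.013 M; run made earlier
- flask: second substrate 0.0250 M

Dawn and midnight differ in second substrate, and that flask is the one asked about.

dawn run (percent of the starting material charged)

| time / s | target / % | starting material / % |
|---|---|---|
| 10.0 | 4.9 | 93.1 |
| 15.0 | 6.6 | 91.9 |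
| 25.0 | 10.9 | 89.3 |
| 40.0 | 15.8 | 83.9 |
| 60.0 | 21.4 | 76.8 |
| 120 | 33.6 | 64.9 |

midnight run (percent of the starting material charged)

| time / min | target / % | starting material / % |
|---|---|---|
| 1.00 | 23.8 | 75.6 |
| 2.00 | 36.7 | 61.1 |
| 3.00 | 46.3 | 52.8 |
| 4.00 | 50.3 | 47.7 |
| 5.00 | 55.4 | 43.1 |
| 6.00 | 58.6 | 39.9 |

(standard deviation of a reading: 0.5 percentage points)



At 120 s, dawn holds 33.6% target against 36.7% in midnight, so it is slower despite more second substrate. But dawn's own rate also needs a look. Divide the rate of making target by the mean fractions of starting material and reagent left, taking reagent as its charge less target. Up to 60.0 s this gives 0.270 min⁻¹; from 60.0 s to 120 s it gives 0.233 min⁻¹. The drop is read here as catalyst loss. It gives 6.92 min, the fade time: the time in which unspent catalyst falls by a factor e. It is a reading with wide scatter, and this reckoning draws no order from it.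

- apparent order in second substrate when 50% of the starting material are converted (percent change of the rate of making target for one percent more second substrate charged)
- factor on the rate of making target when 50% of the starting material are converted if second substrate is charged twice over

The forecast gives −0.22 (range −0.5 to 0.1) and 0.83 (range 0.68 to 1.07), holding that “second substrate seems to act as a mild inhibitor or catalyst binder”.

The flask gives −0.88 and 0.304, both below those ranges.

    free catalyst + added ligand ⇌ idle complex, settled at all times (K = 130 M⁻¹)
    starting material + free catalyst ⇌ catalyst intermediate A (K = 69.0 M⁻¹, k = 280 M⁻¹ s⁻¹)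
    catalyst intermediate A → spent catalyst (k = 0.00540 s⁻¹)
    reagent + catalyst intermediate B → free catalyst + second product (k = 5.50 M⁻¹ s⁻¹)
    reagent + catalyst intermediate A → free catalyst + target (k = 6.60 M⁻¹ s⁻¹)
    second substrate + free catalyst ⇌ catalyst intermediate B (K = 98.0 M⁻¹, k = 18.0 M⁻¹ s⁻¹)

The fade time is shorter than the marked time: it leaves 53.6% unspent at 4.32 min and 11.4% at 15.0 min, while the flask holds 48.3% and then 85.0% spent catalyst, with 35% of the starting material and 16% of the reagent left. If twice the free catalyst fades with the same fade time, and conversion follows unspent catalyst summed over time, the rate at 50% conversion reckons to a factor of 2.87, and the simulated factor is 3.11.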